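The side chain at C8 of the flavanone A ring is a bishomoallylic alcohol, C1'(OH)–C2'H2–C3'H(aryl)–C4'=C5'. This is the retron of a nickel-catalysed reductive diene–aldehyde coupling. The C1'–C2' bond is therefore cut to the (2S)-8-formylflavanone 7 and the 2-aryl-1,3-diene 15, whose terminal =CH2 becomes C2'. In one operation the step joins both halves, delivers hydride to the aryl-bearing diene carbon (C3' stereocentre, ligand control) and keeps the E-C4'=C5' alkene. The coupling is inherently 1,3-anti and the target is 1,3-syn, so C1' is then corrected by benzylic oxidation and CBS reduction. Fluoride finally unmasks the four phenols.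

Key step: step 10

Assumption: primed locants C1'–C9' number the nonenyl side chain outward from ring carbon C8. The ligand antipode written in step 10 is provisional, because the sense of induction on a 2-aryl diene has to be fixed on a model; the other antipode is used if the 3'S series forms.

Step 1
Reactants: 1 2',4'-dihydroxy-6'-methoxyacetophenone
Product: 2 1-[4-(tert-butyldimethylsilyloxy)-2-hydroxy-6-methoxyphenyl]ethanone
Conditions: TBSCl (1.05 equiv), imidazole, CH2Cl2, 0 °C
Reagents that add atoms: tert-butyldimethylsilyl chloride, CC(C)(C)[Si](C)(C)Cl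
Why: Silyl ether formation is selective because the 2'-OH is tied up in a hydrogen bond to the acetyl oxygen and only the free, more acidic 4'-OH is silylated.

Step 2
Reactants: 2 1-[4-(tert-butyldimethylsilyloxy)-2-hydroxy-6-methoxyphenyl]ethanone
Product: 4 7-(tert-butyldimethylsilyloxy)-5-methoxy-4H-chromen-4-one, via enaminone 3 (not isolated)
Conditions: DMF-DMA, toluene, 100 °C; concentrate; TsOH·H2O (1.2 equiv), CH2Cl2, 25–40 °C
Reagents that add atoms: N,N-dimethylformamide dimethyl acetal, COC(OC)N(C)C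
Why: Enaminone chromone synthesis: condensation of the acetyl CH3 with the amide acetal gives 3, and acid then triggers 6-endo attack of the 2'-OH on the enaminone β-carbon with loss of dimethylamine, conditions that aryl TBS ethers tolerate.

Step 3
Reactants: 4 7-(tert-butyldimethylsilyloxy)-5-methoxy-4H-chromen-4-one; 5 4-(tert-butyldimethylsilyloxy)phenylboronic acid
Product: 6 (2S)-7-(tert-butyldimethylsilyloxy)-2-[4-(tert-butyldimethylsilyloxy)phenyl]-5-methoxychroman-4-one
Conditions: [Rh(OH)(cod)]2 (2.5 mol %), (S)-MeO-F12-BIPHEP (5.5 mol %), toluene/H2O, 25–35 °C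
Reagents that add atoms: none
Why: Hayashi–Miyaura rhodium-catalysed asymmetric 1,4-addition is a known entry to flavanones from chromones; the (S)-biaryl bisphosphine exposes the same enone face as in the (S)-3-arylcyclohexanone series and so sets C2 as S, while the base-free medium prevents retro-oxa-Michael racemisation.

Step 4
Reactants: 6 (2S)-7-(tert-butyldimethylsilyloxy)-2-[4-(tert-butyldimethylsilyloxy)phenyl]-5-methoxychroman-4-one
Product: 7 (2S)-7-(tert-butyldimethylsilyloxy)-2-[4-(tert-butyldimethylsilyloxy)phenyl]-5-methoxy-4-oxochromane-8-carbaldehyde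
Conditions: Cl2CHOMe, AgOTf, CH2Cl2, −78 °C; aq NaHCO3
Reagents that add atoms: dichloromethyl methyl ether, COC(Cl)Cl; water, O
Why: Rieche formylation with silver triflate activation runs at low temperature and spares aryl silyl ethers, and it should take C8 because this position is para to 5-OMe and flanked by the small ring oxygen, whereas C6 is wedged between OMe and OTBS and ring B carries only one donor.

Step 5
Reactants: 8 methyl 3-(4-hydroxyphenyl)propanoate
Product: 9 methyl 3-[4-(tert-butyldimethylsilyloxy)phenyl]propanoate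
Conditions: TBSCl, imidazole, DMF, 25 °C
Reagents that add atoms: tert-butyldimethylsilyl chloride, CC(C)(C)[Si](C)(C)Cl
Why: Standard silyl ether formation on the only hydroxyl group.

Step 6
Reactants: 9 methyl 3-[4-(tert-butyldimethylsilyloxy)phenyl]propanoate
Product: 10 3-[4-(tert-butyldimethylsilyloxy)phenyl]propanal
Conditions: DIBAL-H (1.05 equiv), CH2Cl2, −78 °C; Rochelle salt
Reagents that add atoms: none
Why: Partial ester reduction with DIBAL-H stops at the aldehyde because the tetrahedral aluminium alkoxide survives at −78 °C until the quench.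

Step 7
Reactants: 10 3-[4-(tert-butyldimethylsilyloxy)phenyl]propanal
Product: 11 (3S)-1-[4-(tert-butyldimethylsilyloxy)phenyl]hex-5-en-3-ol
Conditions: (R)-BINOL (10 mol %), Ti(OiPr)4 (10 mol %), 4 Å MS, allylSnBu3, CH2Cl2, −20 °C; aq NaHCO3
Reagents that add atoms: allyltributylstannane, C=CC[Sn](CCCC)(CCCC)CCCC
Why: Keck asymmetric allylation: the (R)-BINOL–titanium Lewis acid directs allyl transfer from tin to the Re face of the aldehyde, which sets the carbinol centre (C7' of the target) as S under neutral conditions that keep the aryl silyl ether.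

Step 8
Reactants: 12 4-ethynylphenol
Product: 13 tert-butyl(4-ethynylphenoxy)dimethylsilane
Conditions: TBSCl, imidazole, CH2Cl2, 0–25 °C
Reagents that add atoms: tert-butyldimethylsilyl chloride, CC(C)(C)[Si](C)(C)Cl
Why: Standard silyl ether formation on the phenol, which also stabilises the sensitive ethynylphenol.

Step 9
Reactants: 11 (3S)-1-[4-(tert-butyldimethylsilyloxy)phenyl]hex-5-en-3-ol; 13 tert-butyl(4-ethynylphenoxy)dimethylsilane
Product: 15 (3S,5E)-1,7-bis[4-(tert-butyldimethylsilyloxy)phenyl]octa-5,7-dien-3-ol, via 2-arylbutadiene 14 (not isolated)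
Conditions: Grubbs second-generation catalyst (5–10 mol %), ethylene (1 atm), CH2Cl2, 25–40 °C
Reagents that add atoms: ethylene, C=C
Why: Ethylene-assisted cross enyne metathesis: the alkyne and ethylene give diene 14, whose monosubstituted alkene then undergoes E-selective cross metathesis with 11 while the 1,1-disubstituted styrenyl alkene stays inert, so that only the (5E)-2-aryl-1,3-diene builds up.

Step 10
Reactants: 7 (2S)-7-(tert-butyldimethylsilyloxy)-2-[4-(tert-butyldimethylsilyloxy)phenyl]-5-methoxy-4-oxochromane-8-carbaldehyde; 15 (3S,5E)-1,7-bis[4-(tert-butyldimethylsilyloxy)phenyl]octa-5,7-dien-3-ol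
Product: 16 (2S)-8-{(1R,3R,4E,7S)-1,7-dihydroxy-3,9-bis[4-(tert-butyldimethylsilyloxy)phenyl]non-4-en-1-yl}-7-(tert-butyldimethylsilyloxy)-2-[4-(tert-butyldimethylsilyloxy)phenyl]-5-methoxychroman-4-one (1,3-anti)
Conditions: Ni(cod)2 (10 mol %), (S)-SIPHOS-PE spiro phosphoramidite (12 mol %), Et3B (3 equiv), THF, 25 °C; aq NH4Cl
Reagents that add atoms: none
Why: Proposed new method: Ni(0) bound to one face of the s-cis diene and to the Et3B-activated aldehyde undergoes oxidative cyclisation that joins the formyl carbon to the terminal =CH2 and gives an η3-allyl oxanickelacycle; ethyl transfer from boron, β-hydride elimination (ethene) and C–H reductive elimination at the proximal, aryl-bearing allyl terminus then release the borinate of 16. The closest known reactions are the nickel/Et3B homoallylation of aromatic aldehydes with 2-substituted 1,3-dienes such as isoprene (same regiochemistry, 1,3-anti) and its enantioselective form with spiro phosphoramidites on 1,4-diaryl dienes, and what is new is ligand control on a 2-aryl-4-alkyl diene. No ring of the product is closed; the only ring is the transient five-membered oxanickelacycle in its σ-allyl form. C3' is set by the ligand-selected diene face, because hydride arrives from nickel on that face, and C1' follows from the cyclisation geometry that keeps the bulky flavanone aryl group pseudo-equatorial and away from the C3' aryl group, which gives the 1,3-anti (1'R,3'R) pair. Regioselectivity is secured by the substrate, since both the 2-aryl and the 4-alkyl group raise the HOMO coefficient at the unsubstituted =CH2, and the syn-allyl geometry keeps C4'=C5' as E. Chemoselectivity for CHO over the C4 ketone rests on Et3B, which does not promote ketone coupling, and the neutral borinate avoids 7-O to 1'-O silyl migration.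

Step 11
Reactants: 16 the 1,3-anti (1'R,3'R) diol
Product: 17 (2S)-8-{(3R,4E,7S)-7-hydroxy-3,9-bis[4-(tert-butyldimethylsilyloxy)phenyl]non-4-enoyl}-7-(tert-butyldimethylsilyloxy)-2-[4-(tert-butyldimethylsilyloxy)phenyl]-5-methoxychroman-4-one
Conditions: activated MnO2 (excess), CH2Cl2, 25 °C
Reagents that add atoms: none
Why: Manganese dioxide oxidation is specific for the activated benzylic carbinol, leaves the homoallylic C7'-OH untouched and cannot disturb C3', which is β and not α to the new carbonyl group.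

Step 12
Reactants: 17 the C1' ketone
Product: 18 (2S)-8-{(1S,3R,4E,7S)-1,7-dihydroxy-3,9-bis[4-(tert-butyldimethylsilyloxy)phenyl]non-4-en-1-yl}-7-(tert-butyldimethylsilyloxy)-2-[4-(tert-butyldimethylsilyloxy)phenyl]-5-methoxychroman-4-one (1,3-syn)
Conditions: (R)-Me-CBS (0.3 equiv), catecholborane (2.5 equiv), toluene, −60 to −30 °C; MeOH, pH 7 buffer
Reagents that add atoms: none
Why: Corey–Bakshi–Shibata reduction: the (R)-oxazaborolidine binds the exocyclic ketone anti to its bulky, twisted aryl group (large substituent) and delivers hydride as in the acetophenone-to-(S)-alcohol model to set C1' as S, while the C4 carbonyl, a planar vinylogous carbonate screened by the peri 5-OMe, should react more slowly.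

Step 13
Reactants: 18 the tetrakis-TBS ether of the target
Product: 19 CNP0415883.1, (2S)-7-hydroxy-8-[(1S,3R,4E,7S)-1,7-dihydroxy-3,9-bis(4-hydroxyphenyl)non-4-en-1-yl]-2-(4-hydroxyphenyl)-5-methoxychroman-4-one
Conditions: TBAF/AcOH (1:1, 4.5 equiv), THF, 0 °C
Reagents that add atoms: none
Why: Fluoride-induced cleavage of the four aryl silyl ethers is fast at 0 °C, and the acetic acid buffer keeps the medium near neutral so that neither the flavanone C2 centre (retro-oxa-Michael) nor the ionisable C1' carbinol (ortho-quinone methide) is put at risk.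

Compound list
1 | 2',4'-dihydroxy-6'-methoxyacetophenone | CC(=O)c1c(O)cc(O)cc1OC | starting material
2 | 1-[4-(tert-butyldimethylsilyloxy)-2-hydroxy-6-methoxyphenyl]ethanone | CC(=O)c1c(O)cc(O[Si](C)(C)C(C)(C)C)cc1OC | intermediate
3 | (E)-1-[4-(tert-butyldimethylsilyloxy)-2-hydroxy-6-methoxyphenyl]-3-(dimethylamino)prop-2-en-1-one (not isolated) | CN(C)/C=C/C(=O)c1c(O)cc(O[Si](C)(C)C(C)(C)C)cc1OC | intermediate
4 | 7-(tert-butyldimethylsilyloxy)-5-methoxy-4H-chromen-4-one | COc1cc(O[Si](C)(C)C(C)(C)C)cc2occc(=O)c12 | intermediate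
5 | 4-(tert-butyldimethylsilyloxy)phenylboronic acid | OB(O)c1ccc(O[Si](C)(C)C(C)(C)C)cc1 | starting material
6 | (2S)-7-(tert-butyldimethylsilyloxy)-2-[4-(tert-butyldimethylsilyloxy)phenyl]-5-methoxychroman-4-one | COc1cc(O[Si](C)(C)C(C)(C)C)cc2c1C(=O)C[C@@H](c1ccc(O[Si](C)(C)C(C)(C)C)cc1)O2 | intermediate
7 | (2S)-7-(tert-butyldimethylsilyloxy)-2-[4-(tert-butyldimethylsilyloxy)phenyl]-5-methoxy-4-oxochromane-8-carbaldehyde | COc1cc(O[Si](C)(C)C(C)(C)C)c(C=O)c2c1C(=O)C[C@@H](c1ccc(O[Si](C)(C)C(C)(C)C)cc1)O2 | intermediate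
8 | methyl 3-(4-hydroxyphenyl)propanoate | COC(=O)CCc1ccc(O)cc1 | starting material
9 | methyl 3-[4-(tert-butyldimethylsilyloxy)phenyl]propanoate | COC(=O)CCc1ccc(O[Si](C)(C)C(C)(C)C)cc1 | intermediate
10 | 3-[4-(tert-butyldimethylsilyloxy)phenyl]propanal | O=CCCc1ccc(O[Si](C)(C)C(C)(C)C)cc1 | intermediate
11 | (3S)-1-[4-(tert-butyldimethylsilyloxy)phenyl]hex-5-en-3-ol | C=CC[C@@H](O)CCc1ccc(O[Si](C)(C)C(C)(C)C)cc1 | intermediate
12 | 4-ethynylphenol | C#Cc1ccc(O)cc1 | starting material
13 | tert-butyl(4-ethynylphenoxy)dimethylsilane | C#Cc1ccc(O[Si](C)(C)C(C)(C)C)cc1 | intermediate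
14 | 2-[4-(tert-butyldimethylsilyloxy)phenyl]buta-1,3-diene (not isolated) | C=CC(=C)c1ccc(O[Si](C)(C)C(C)(C)C)cc1 | intermediate
15 | (3S,5E)-1,7-bis[4-(tert-butyldimethylsilyloxy)phenyl]octa-5,7-dien-3-ol | C=C(/C=C/C[C@@H](O)CCc1ccc(O[Si](C)(C)C(C)(C)C)cc1)c1ccc(O[Si](C)(C)C(C)(C)C)cc1 | intermediate
16 | (2S,1'R,3'R,4'E,7'S) 1,3-anti coupling product, tetrakis-TBS ether | COc1cc(O[Si](C)(C)C(C)(C)C)c([C@H](O)C[C@H](/C=C/C[C@@H](O)CCc2ccc(O[Si](C)(C)C(C)(C)C)cc2)c2ccc(O[Si](C)(C)C(C)(C)C)cc2)c2c1C(=O)C[C@@H](c1ccc(O[Si](C)(C)C(C)(C)C)cc1)O2 | intermediate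
17 | (2S,3'R,4'E,7'S) C1' ketone, tetrakis-TBS ether | COc1cc(O[Si](C)(C)C(C)(C)C)c(C(=O)C[C@H](/C=C/C[C@@H](O)CCc2ccc(O[Si](C)(C)C(C)(C)C)cc2)c2ccc(O[Si](C)(C)C(C)(C)C)cc2)c2c1C(=O)C[C@@H](c1ccc(O[Si](C)(C)C(C)(C)C)cc1)O2 | intermediate
18 | (2S,1'S,3'R,4'E,7'S) 1,3-syn diol, tetrakis-TBS ether of the target | COc1cc(O[Si](C)(C)C(C)(C)C)c([C@@H](O)C[C@H](/C=C/C[C@@H](O)CCc2ccc(O[Si](C)(C)C(C)(C)C)cc2)c2ccc(O[Si](C)(C)C(C)(C)C)cc2)c2c1C(=O)C[C@@H](c1ccc(O[Si](C)(C)C(C)(C)C)cc1)O2 | intermediate
19 | CNP0415883.1 | COc1cc(O)c([C@@H](O)C[C@H](/C=C/C[C@@H](O)CCc2ccc(O)cc2)c2ccc(O)cc2)c2c1C(=O)C[C@@H](c1ccc(O)cc1)O2 | target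

Total step count: 13.
Longest linear sequence: 8 steps (1–4 then 10–13; equally 5–7, 9 then 10–13).

Steps most likely to fail

1. Step 10.
- What may go wrong: the ligand may discriminate poorly between the two diene faces. Oxidative cyclisation may also be sluggish with the doubly ortho-substituted, electron-rich aldehyde.
- Route of the fallback: it uses known chemistry, forms the same bond, sets out from 15 and 7, and comes back at 17.
- Setting C3': diene 15 is silylated (TESCl, imidazole) to the triethylsilyl ether F1. A cationic cobalt(I)–phosphinooxazoline catalyst with pinacolborane then effects the known enantioselective 1,2-hydroboration of 2-substituted 1,3-dienes and gives the homoallylic pinacol boronate F2 with C3' already set.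
- Making the nucleophile: sodium perborate gives the primary alcohol F3, and Appel iodination (I2, PPh3, imidazole) gives the primary iodide F4. Iodine–lithium exchange (t-BuLi, Et2O, −78 °C) gives the alkyllithium F5, and ClTi(OiPr)3 turns it into the aldehyde-selective alkyltitanium triisopropoxide F6.
- Coupling and return: F6 adds to the formyl group of 7 without touching the C4 ketone and gives the C1'-epimeric carbinols F7. MnO2 erases C1' to give the TES-protected ketone F8, and PPTS in methanol removes the TES group to give 17.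

2. Step 12.
- What may go wrong: hydride may also be delivered to the C4 carbonyl, or the facial selectivity at the hindered twisted ketone may be low.
- Route of the fallback: it replaces external catalyst control by hydride delivery from a reagent anchored on the neighbouring 7-OH. It sets out from 17 and comes back at 19.
- Unmasking the anchor: one equivalent of buffered fluoride at low temperature removes the most labile silyl group. This is the group on O7, whose phenoxide is a vinylogous carboxylate flanked by the acyl group. The product is the ortho-hydroxyaryl ketone F9.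
- Reduction and return: (+)-DIP-Cl binds this phenol and reduces only the chelated C1' ketone, with the reversed sense known for ortho-hydroxyaryl ketones, to give the (1'S)-carbinol tris-TBS ether F10. The conditions of step 13 then give 19.

3. Step 4.
- What may go wrong: attack may occur at C6. The triflic acid formed may also cause loss of the 7-O-silyl group or opening of the heterocycle.
- Route of the fallback: it splits the task into neutral halogenation and reductive carbonylation. It sets out from 6 and comes back at 7.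
- Sequence: N-iodosuccinimide in MeCN, a bulkier electrophile that is more sensitive to the OMe/OTBS cleft at C6, gives the 8-iodoflavanone F11. Stille-type carbonylative reduction (Pd(PPh3)4, CO, slow addition of Bu3SnH, THF, 50 °C) then gives 7.

Further compounds
F1 | step 10 | (3S,5E)-1,7-bis[4-(tert-butyldimethylsilyloxy)phenyl]-3-(triethylsilyloxy)octa-5,7-diene | C=C(/C=C/C[C@@H](O[Si](CC)(CC)CC)CCc1ccc(O[Si](C)(C)C(C)(C)C)cc1)c1ccc(O[Si](C)(C)C(C)(C)C)cc1
F2 | step 10 | pinacol (2R,3E,6S)-2,8-bis[4-(tert-butyldimethylsilyloxy)phenyl]-6-(triethylsilyloxy)oct-3-en-1-ylboronate | CC1(C)OB(C[C@H](/C=C/C[C@@H](O[Si](CC)(CC)CC)CCc2ccc(O[Si](C)(C)C(C)(C)C)cc2)c2ccc(O[Si](C)(C)C(C)(C)C)cc2)OC1(C)C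
F3 | step 10 | (2R,3E,6S)-2,8-bis[4-(tert-butyldimethylsilyloxy)phenyl]-6-(triethylsilyloxy)oct-3-en-1-ol | OC[C@H](/C=C/C[C@@H](O[Si](CC)(CC)CC)CCc1ccc(O[Si](C)(C)C(C)(C)C)cc1)c1ccc(O[Si](C)(C)C(C)(C)C)cc1
F4 | step 10 | (2R,3E,6S)-1-iodo-2,8-bis[4-(tert-butyldimethylsilyloxy)phenyl]-6-(triethylsilyloxy)oct-3-ene | IC[C@H](/C=C/C[C@@H](O[Si](CC)(CC)CC)CCc1ccc(O[Si](C)(C)C(C)(C)C)cc1)c1ccc(O[Si](C)(C)C(C)(C)C)cc1
F5 | step 10 | the alkyllithium from F4 (in situ) | [Li]C[C@H](/C=C/C[C@@H](O[Si](CC)(CC)CC)CCc1ccc(O[Si](C)(C)C(C)(C)C)cc1)c1ccc(O[Si](C)(C)C(C)(C)C)cc1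
F6 | step 10 | the alkyltitanium triisopropoxide from F5 (in situ) | CC(C)O[Ti](OC(C)C)(OC(C)C)C[C@H](/C=C/C[C@@H](O[Si](CC)(CC)CC)CCc1ccc(O[Si](C)(C)C(C)(C)C)cc1)c1ccc(O[Si](C)(C)C(C)(C)C)cc1
F7 | step 10 | C1'-epimeric carbinols, 7'-O-TES analogue of 16 and 18 | COc1cc(O[Si](C)(C)C(C)(C)C)c(C(O)C[C@H](/C=C/C[C@@H](O[Si](CC)(CC)CC)CCc2ccc(O[Si](C)(C)C(C)(C)C)cc2)c2ccc(O[Si](C)(C)C(C)(C)C)cc2)c2c1C(=O)C[C@@H](c1ccc(O[Si](C)(C)C(C)(C)C)cc1)O2
F8 | step 10 | 7'-O-TES ether of ketone 17 | COc1cc(O[Si](C)(C)C(C)(C)C)c(C(=O)C[C@H](/C=C/C[C@@H](O[Si](CC)(CC)CC)CCc2ccc(O[Si](C)(C)C(C)(C)C)cc2)c2ccc(O[Si](C)(C)C(C)(C)C)cc2)c2c1C(=O)C[C@@H](c1ccc(O[Si](C)(C)C(C)(C)C)cc1)O2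
F9 | step 12 | 7-hydroxy ketone, tris-TBS ether | COc1cc(O)c(C(=O)C[C@H](/C=C/C[C@@H](O)CCc2ccc(O[Si](C)(C)C(C)(C)C)cc2)c2ccc(O[Si](C)(C)C(C)(C)C)cc2)c2c1C(=O)C[C@@H](c1ccc(O[Si](C)(C)C(C)(C)C)cc1)O2
F10 | step 12 | 7-hydroxy (1'S)-carbinol, tris-TBS ether | COc1cc(O)c([C@@H](O)C[C@H](/C=C/C[C@@H](O)CCc2ccc(O[Si](C)(C)C(C)(C)C)cc2)c2ccc(O[Si](C)(C)C(C)(C)C)cc2)c2c1C(=O)C[C@@H](c1ccc(O[Si](C)(C)C(C)(C)C)cc1)O2
F11 | step 4 | (2S)-7-(tert-butyldimethylsilyloxy)-2-[4-(tert-butyldimethylsilyloxy)phenyl]-8-iodo-5-methoxychroman-4-one | COc1cc(O[Si](C)(C)C(C)(C)C)c(I)c2c1C(=O)C[C@@H](c1ccc(O[Si](C)(C)C(C)(C)C)cc1)O2
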